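The hydroazulene core is cut at C5–C1 and C5–C6 (C1 = methyl-bearing fusion carbon, C5 = fusion CH, C6 and C10 = ester carbinols). Six carbons of the seven-membered ring (C1, C6, C7, C8, C9, C10), the C8 methyl and the C10 oxygen are recognised as a 4-methyl-2-silyloxyphenyl ring; C5 is inserted as a ketocarbenoid. One enantioselective intramolecular Buchner reaction of a 1-diazo-4-arylbutan-2-one thus closes the five-membered ring, expands the arene to the seven-membered ring and sets C5. The aryl oxygen is carried as a triisopropylsilyl ether so that the derived enol ether later delivers the C1 methyl and C10 ketone under base.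

Key step: step 5

Assumption: the enantiomer of the bis(oxazoline) ligand can be chosen so as to induce the (8aR) azulenone.

Numbering used in all names: C1 = fusion carbon that receives the angular methyl; C2, C3 = methylenes; C4 = isopropyl carbinol; C5 = fusion CH; C6 to C10 = the other seven-membered-ring carbons (C6 next to C5, C10 next to C1), methyl on C8. β is the face of the C1 methyl and the C4 hydroxyl, α the face of H5. "Dauc" in a name means this trans-fused 5αH-hydroazulene with 1β-methyl, 8-methyl and 4α-isopropyl groups.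

Step 1
Reactants: 1 2-hydroxy-4-methylbenzaldehyde
Product: 2 4-methyl-2-(triisopropylsilyloxy)benzaldehyde
Conditions: TIPSCl, imidazole, DMF, rt
Reagents that add atoms: chlorotriisopropylsilane, CC(C)[Si](Cl)(C(C)C)C(C)C
Why: Imidazole-promoted silylation of the phenol; the silyl ether should survive to step 8 and, unlike a methyl ether, can then be removed by fluoride so that the C10 ketone is released under base.

Step 2
Reactants: 2 4-methyl-2-(triisopropylsilyloxy)benzaldehyde; 3 benzyl 2-(diethoxyphosphoryl)acetate
Product: 4 benzyl (E)-3-[4-methyl-2-(triisopropylsilyloxy)phenyl]prop-2-enoate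
Conditions: NaH, THF, 0 °C to rt
Reagents that add atoms: none
Why: Horner–Wadsworth–Emmons olefination with a stabilised phosphonate anion should give the E ester; the benzyl ester avoids a later hydroxide saponification, which would endanger the aryl silyl ether.

Step 3
Reactants: 4 benzyl (E)-3-[4-methyl-2-(triisopropylsilyloxy)phenyl]prop-2-enoate
Product: 5 3-[4-methyl-2-(triisopropylsilyloxy)phenyl]propanoic acid
Conditions: H2 (1 atm), 10% Pd/C, EtOAc, rt
Reagents that add atoms: none
Why: Catalytic hydrogenation should saturate the alkene and hydrogenolyse the benzyl ester in one operation, leaving the aryl silyl ether intact.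

Step 4
Reactants: 5 3-[4-methyl-2-(triisopropylsilyloxy)phenyl]propanoic acid; 6 (trimethylsilyl)diazomethane
Product: 8 1-diazo-4-[4-methyl-2-(triisopropylsilyloxy)phenyl]butan-2-one, via acid chloride 7 (not isolated)
Conditions: (COCl)2, DMF (cat.), CH2Cl2, 0 °C to rt; evaporate; TMSCHN2 (2 equiv), THF/MeCN, 0 °C to rt; evaporate
Reagents that add atoms: none
Why: Acid chloride formation followed by C-acylation of the silyl diazomethane with loss of the silyl group to chloride, the safe variant of the Arndt–Eistert diazoketone synthesis.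

Step 5
Reactants: 8 1-diazo-4-[4-methyl-2-(triisopropylsilyloxy)phenyl]butan-2-one
Product: 10 (8aR)-6-methyl-4-(triisopropylsilyloxy)-3,8a-dihydroazulen-1(2H)-one, via norcaradiene 9 (not isolated)
Conditions: Cu(MeCN)4PF6 (5 mol %), 2,2'-(propane-2,2-diyl)bis(4-phenyl-4,5-dihydrooxazole) (6 mol %, whichever enantiomer leads to the 8aR azulenone), Na[B(3,5-(CF3)2C6H3)4] (6 mol %), CH2Cl2, reflux, slow addition of 8; filtration through neutral alumina, used at once
Reagents that add atoms: none
Why: The Cu(MeCN)4PF6/bis(oxazoline) catalyst turns the diazoketone into an electrophilic ketocarbenoid at C5, which adds across the ipso–ortho (C1–C6) π bond of the arene to give norcaradiene 9; this opens by a thermally allowed disrotatory six-electron electrocyclic reaction to cycloheptatriene 10 (intramolecular Buchner reaction, the known behaviour of 1-diazo-4-arylbutan-2-ones). The five-membered ring closes in the [2+1] cycloaddition through the new C5–C1 bond, and the seven-membered ring arises by ring expansion when the C1–C6 bond of the cyclopropane breaks, C5–C6 being the second new bond. The only new stereocentre, C5, is set in the cyclopropanation by the C2-symmetric ligand, which differentiates the enantiotopic faces of the carbenoid, and it is untouched by the ring opening. The step needs attack at the unsubstituted ortho bond and not at the C1–C10 bond or by aromatic substitution: the bulky ortho silyloxy group shields the C1–C10 side, and C6, meta to both the oxygen and the methyl group, is not activated for electrophilic substitution. The non-coordinating borate counter-ion and slow addition should keep the cationic catalyst active and suppress carbene dimerisation.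

Step 6
Reactants: 10 (8aR)-6-methyl-4-(triisopropylsilyloxy)-3,8a-dihydroazulen-1(2H)-one
Product: 11 (1R,8aR)-1-isopropyl-6-methyl-4-(triisopropylsilyloxy)-1,2,3,8a-tetrahydroazulen-1-ol
Conditions: iPrMgCl, anhydrous CeCl3, THF, −78 °C; then 10, −78 °C; aq. NH4Cl
Reagents that add atoms: isopropylmagnesium chloride, CC(C)[Mg]Cl
Why: Organocerium 1,2-addition, chosen because the ketone is easily enolised at C5; the reagent should attack the convex α face, anti to the C6 arm on C5, so that C4 carries its hydroxyl on the β face.

Step 7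
Reactants: 11 (1R,8aR)-1-isopropyl-6-methyl-4-(triisopropylsilyloxy)-1,2,3,8a-tetrahydroazulen-1-ol
Product: 12 1β,10β-methano adduct of 11 (cyclopropane C1–C10–CH2 with CH2 on the β face, OTIPS on C10, 4β-OH, 5α-H, diene C6=C7–C8(CH3)=C9)
Conditions: Et2Zn, CH2I2, CH2Cl2, −10 to 0 °C; aq. NH4Cl
Reagents that add atoms: diiodomethane, ICI
Why: Hydroxyl-directed Simmons–Smith cyclopropanation (Furukawa variant): the zinc alkoxide of the C4 hydroxyl should hold the carbenoid on the β face and deliver CH2 to the most electron-rich alkene, the silyl enol ether C1=C10, which sets quaternary C1 with the new carbon β (cis to the C4 oxygen, trans to H5).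

Step 8
Reactants: 12 1β,10β-methano adduct of 11
Product: 14 4β-hydroxydauca-6,8-dien-10-one, via cyclopropanol 13 (not isolated)
Conditions: Bu4NF, THF, 0 °C to rt; then MeOH, K2CO3 (cat.), rt
Reagents that add atoms: none
Why: Fluoride desilylation then base-induced opening of the cyclopropanolate (Conia-type homoenolate cleavage): the C10–CH2 bond breaks toward the less substituted carbon, which is protonated to the C1 methyl with C1 unchanged; base is chosen because acid would protonate the diene and expand the 1-alkenylcyclopropanol to a cyclobutanone.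

Step 9
Reactants: 14 4β-hydroxydauca-6,8-dien-10-one
Product: 16 4β,6-dihydroxydauc-8-en-10-one as a mixture of C6 epimers, via boronate 15 (not isolated)
Conditions: B2pin2, CuCl (10 mol %), bis[2-(diphenylphosphino)phenyl] ether (10 mol %), NaOtBu (15 mol %), MeOH (2 equiv), THF, rt; then 30% H2O2, pH 7 phosphate buffer, 0 °C to rt
Reagents that add atoms: hydrogen peroxide, OO
Why: Copper-catalysed conjugate borylation in the 1,6 sense (the β-carbon C8 is fully substituted, so the boryl copper species should add at the δ-carbon C6) and oxidation of the C–B bond; the C6 configuration does not matter because step 10 erases it, and a deconjugated C7=C8 isomer would serve equally.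

Step 10
Reactants: 16 4β,6-dihydroxydauc-8-en-10-one as a mixture of C6 epimers
Product: 17 4β-hydroxydauc-8-ene-6,10-dione
Conditions: Dess–Martin periodinane, pyridine, CH2Cl2, 0 °C to rt; used without delay
Reagents that add atoms: none
Why: Dess–Martin oxidation of the secondary C6 alcohol, the tertiary C4 alcohol being inert; both C6 epimers should converge on one ene-dione.

Step 11
Reactants: 17 4β-hydroxydauc-8-ene-6,10-dione
Product: 18 4β,6α-dihydroxydauc-8-en-10-one
Conditions: Me4NBH(OAc)3, MeCN/AcOH (1:1), −20 to 0 °C; then DBU (cat.), CH2Cl2, rt, only if a deconjugated isomer is present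
Reagents that add atoms: none
Why: Evans–Saksena reduction: the C4 hydroxyl exchanges onto boron and should deliver hydride to the C6 carbonyl on its own β face through a six-membered transition state, giving the 1,3-anti diol with the C6 hydroxyl α, while the C10 enone, with no hydroxyl in reach, is left alone.

Step 12
Reactants: 18 4β,6α-dihydroxydauc-8-en-10-one
Product: 19 dauc-8-ene-4β,6α,10α-triol
Conditions: LiBH(s-Bu)3 (L-Selectride), THF, −78 °C; MeOH, aq. NH4Cl
Reagents that add atoms: none
Why: 1,2-Reduction of a β,β-disubstituted enone by a bulky trialkylborohydride: a small hydride would add along the axial line anti to the C1 methyl and give the 10β-ol, whereas LiBH(s-Bu)3 is expected to avoid the axial H5 and H7 on the α face and enter from the equatorial direction, setting C10 as the axial 10α-alcohol trans to the C1 methyl (the behaviour known for 4,4-dimethyl-3-keto steroids).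

Step 13
Reactants: 19 dauc-8-ene-4β,6α,10α-triol; 20 angelic acid
Product: 22 6α,10α-bis[(Z)-2-methylbut-2-enoyloxy]dauc-8-en-4β-ol (CNP0183261.1), via mixed anhydride 21 (not isolated)
Conditions: 20 (3 equiv in all, of which 2 are consumed), 2,4,6-trichlorobenzoyl chloride (3 equiv), Et3N (3.5 equiv), toluene, rt; then 19, 80 °C, until the 6-monoester is consumed
Reagents that add atoms: angelic acid (second equivalent of 20), C/C=C(/C)C(=O)O
Why: Yamaguchi-type esterification through the preformed mixed anhydride without DMAP, conditions that should transfer the (Z)-acyl group without isomerisation to the tiglate; two equivalents of anhydride 21 are consumed, one for each secondary hydroxyl (the less hindered C6 hydroxyl first, the neopentylic C10 hydroxyl on continued heating), both with retention, and the tertiary C4 hydroxyl does not react.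

Compound list
1 | 2-hydroxy-4-methylbenzaldehyde | Cc1ccc(C=O)c(O)c1 | starting material
2 | 4-methyl-2-(triisopropylsilyloxy)benzaldehyde | Cc1ccc(C=O)c(O[Si](C(C)C)(C(C)C)C(C)C)c1 | intermediate
3 | benzyl 2-(diethoxyphosphoryl)acetate | CCOP(=O)(CC(=O)OCc1ccccc1)OCC | starting material
4 | benzyl (E)-3-[4-methyl-2-(triisopropylsilyloxy)phenyl]prop-2-enoate | Cc1ccc(/C=C/C(=O)OCc2ccccc2)c(O[Si](C(C)C)(C(C)C)C(C)C)c1 | intermediate
5 | 3-[4-methyl-2-(triisopropylsilyloxy)phenyl]propanoic acid | Cc1ccc(CCC(=O)O)c(O[Si](C(C)C)(C(C)C)C(C)C)c1 | intermediate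
6 | (trimethylsilyl)diazomethane | C[Si](C)(C)C=[N+]=[N-] | starting material
7 | 3-[4-methyl-2-(triisopropylsilyloxy)phenyl]propanoyl chloride | Cc1ccc(CCC(=O)Cl)c(O[Si](C(C)C)(C(C)C)C(C)C)c1 | intermediate
8 | 1-diazo-4-[4-methyl-2-(triisopropylsilyloxy)phenyl]butan-2-one | Cc1ccc(CCC(=O)C=[N+]=[N-])c(O[Si](C(C)C)(C(C)C)C(C)C)c1 | intermediate
9 | norcaradiene valence isomer of 10 (cyclopropane C1–C5–C6, cyclohexadiene C10=C9 and C8=C7) | O=C1CC[C@@]23[C@H]1[C@H]3C=C(C)C=C2O[Si](C(C)C)(C(C)C)C(C)C | intermediate
10 | (8aR)-6-methyl-4-(triisopropylsilyloxy)-3,8a-dihydroazulen-1(2H)-one | O=C1CCC2=C(O[Si](C(C)C)(C(C)C)C(C)C)C=C(C)C=C[C@@H]12 | intermediate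
11 | (1R,8aR)-1-isopropyl-6-methyl-4-(triisopropylsilyloxy)-1,2,3,8a-tetrahydroazulen-1-ol (4β-OH, 4α-isopropyl, 5α-H) | C1=CC(C)=CC(O[Si](C(C)C)(C(C)C)C(C)C)=C2CC[C@@](O)(C(C)C)[C@H]12 | intermediate
12 | 1β,10β-methano adduct of 11 (cyclopropane C1–C10–CH2, CH2 β, 10-OTIPS, 4β-OH, 5α-H) | C1=CC(C)=C[C@]3(O[Si](C(C)C)(C(C)C)C(C)C)C[C@@]32CC[C@@](O)(C(C)C)[C@H]12 | intermediate
13 | cyclopropanol from 12 (10-OH in place of 10-OTIPS) | C1=CC(C)=C[C@]3(O)C[C@@]32CC[C@@](O)(C(C)C)[C@H]12 | intermediate
14 | 4β-hydroxydauca-6,8-dien-10-one | C1=CC(C)=CC(=O)[C@@]2(C)CC[C@@](O)(C(C)C)[C@H]12 | intermediate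
15 | 6-(4,4,5,5-tetramethyl-1,3,2-dioxaborolan-2-yl)-4β-hydroxydauc-8-en-10-one, C6 epimers | CC1(C)OB(OC1(C)C)C1CC(C)=CC(=O)[C@@]2(C)CC[C@@](O)(C(C)C)[C@H]12 | intermediate
16 | 4β,6-dihydroxydauc-8-en-10-one, C6 epimers | OC1CC(C)=CC(=O)[C@@]2(C)CC[C@@](O)(C(C)C)[C@H]12 | intermediate
17 | 4β-hydroxydauc-8-ene-6,10-dione | O=C1CC(C)=CC(=O)[C@@]2(C)CC[C@@](O)(C(C)C)[C@H]12 | intermediate
18 | 4β,6α-dihydroxydauc-8-en-10-one | O[C@H]1CC(C)=CC(=O)[C@@]2(C)CC[C@@](O)(C(C)C)[C@H]12 | intermediate
19 | dauc-8-ene-4β,6α,10α-triol | O[C@H]1CC(C)=C[C@@H](O)[C@@]2(C)CC[C@@](O)(C(C)C)[C@H]12 | intermediate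
20 | angelic acid, (Z)-2-methylbut-2-enoic acid | C/C=C(/C)C(=O)O | starting material
21 | (Z)-2-methylbut-2-enoic 2,4,6-trichlorobenzoic anhydride | C/C=C(/C)C(=O)OC(=O)c1c(Cl)cc(Cl)cc1Cl | intermediate
22 | 6α,10α-bis[(Z)-2-methylbut-2-enoyloxy]dauc-8-en-4β-ol; (1R,3aS,4R,8S,8aS)-1-hydroxy-1-isopropyl-3a,6-dimethyl-1,2,3,3a,4,7,8,8a-octahydroazulene-4,8-diyl bis[(Z)-2-methylbut-2-enoate] | C/C=C(/C)C(=O)O[C@H]1CC(C)=C[C@@H](OC(=O)/C(C)=C\C)[C@@]2(C)CC[C@@](O)(C(C)C)[C@H]12 | target

Total step count: 13. Longest linear sequence: 13 steps, from 1.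

Steps most likely to fail

Step 5. The copper carbenoid may discriminate poorly between the enantiotopic faces, and the labile trienol ether may be lost on handling. Fallback: setting out from 8, the reaction is run with achiral Rh2(OAc)4 (1 mol %, CH2Cl2, reflux), a dependable Buchner catalyst, to give racemic 6-methyl-4-(triisopropylsilyloxy)-3,8a-dihydroazulen-1(2H)-one F1. Isopropylcerium addition as in step 6 then gives 11 together with its mirror image ent-11 F2. Preparative chromatography on a chiral stationary phase separates the two, and the route is rejoined at 11.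

Step 12. Hydride may be delivered to the wrong face of the C10 carbonyl, along the axial line anti to the C1 methyl, giving the 10β-alcohol. Fallback: setting out from 18, the C6 hydroxyl is first esterified with mixed anhydride 21 (toluene, 60 °C) to give 6α-angeloyloxy-4β-hydroxydauc-8-en-10-one F3. Luche reduction (NaBH4, CeCl3·7H2O, MeOH, −78 °C) is then used deliberately for its axial attack and should give 6α-angeloyloxydauc-8-ene-4β,10β-diol F4. Mitsunobu esterification of F4 with angelic acid 20 (PPh3, diisopropyl azodicarboxylate, toluene, 0 °C to rt) inverts C10 and returns to the route at 22.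

Step 9. The boryl copper species may add slowly or in the 1,4 sense at the hindered dienone, and the allylic boronate may be lost by protodeboronation. Fallback: setting out from 14, hydroxyl-assisted epoxidation of the more electron-rich C6=C7 bond (m-chloroperoxybenzoic acid, NaHCO3, CH2Cl2, 0 °C) gives 6β,7β-epoxy-4β-hydroxydauc-8-en-10-one F5, whose epoxide configuration is immaterial. Isomerisation of the vinyl epoxide with zerovalent palladium, Pd(PPh3)4 (5 mol %, THF, rt), through the π-allyl alkoxide and a hydride shift should give the ene-dione, and the route is rejoined at 17.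

Further compounds
F1 | step 5 | racemic 6-methyl-4-(triisopropylsilyloxy)-3,8a-dihydroazulen-1(2H)-one | O=C1CCC2=C(O[Si](C(C)C)(C(C)C)C(C)C)C=C(C)C=CC12
F2 | step 5 | ent-11, (1S,8aS)-1-isopropyl-6-methyl-4-(triisopropylsilyloxy)-1,2,3,8a-tetrahydroazulen-1-ol | C1=CC(C)=CC(O[Si](C(C)C)(C(C)C)C(C)C)=C2CC[C@](O)(C(C)C)[C@@H]12
F3 | step 12 | 6α-angeloyloxy-4β-hydroxydauc-8-en-10-one | C/C=C(/C)C(=O)O[C@H]1CC(C)=CC(=O)[C@@]2(C)CC[C@@](O)(C(C)C)[C@H]12
F4 | step 12 | 6α-angeloyloxydauc-8-ene-4β,10β-diol | C/C=C(/C)C(=O)O[C@H]1CC(C)=C[C@H](O)[C@@]2(C)CC[C@@](O)(C(C)C)[C@H]12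
F5 | step 9 | 6β,7β-epoxy-4β-hydroxydauc-8-en-10-one | [C@H]13O[C@@H]3C(C)=CC(=O)[C@@]2(C)CC[C@@](O)(C(C)C)[C@H]12
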